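Late in the run a molecule of target sits either in solution or in crystals, and in solution the dissolved gas can take it for good, so we reckon what that loss costs by the end.

    gas phase ⇌ dissolved gas, rate k1*(csat - [dissolved gas]) (k1 = 1.87 /s, csat = 2.4 mM)
    starting material + dissolved gas ⇌ target (K2 = 506 /M, k2 = 88.2 /M/s)
    dissolved gas + target → over-reacted product (k3 = 174 /M/s)
    starting material + target → side product (k4 = 1.55 /M/s)
    crystals ⇌ target, rate k5*(cs5 - [target]) while solid is left; crystals form when [target] > cs5 (cs5 = 1.4 mM, k5 = 0.661 /s)

starting material 0.020 M; gas phase 2.4 mM (held); time 25 s

- eta: doubling the dissolution coefficient of step 5, all else as stated
- alpha: doubling the saturation concentration of gas phase, all else as stated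
- beta: doubling the solubility in step 5, all else as stated
- zeta: doubling the transfer coefficient of step 1, all else as stated

- the target and crystals together standing at 25 s, as a percentage of the starting material charged
- the change that raises the amount of target and crystals together at 25 s, in percent of the starting material charged most ("none" if none brings more than 2 percentage points) (eta / alpha / beta / zeta / none)
- amount of target and crystals together at 25 s, in percent of the starting material charged, after beta

- a species is counted by the starting material in it: one side product counts as two
- amounts and yields of target count crystals too
- given per volume of solution although it is solid: crystals
- at the start none of the gas is dissolved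
- run time (flask): 25 s

We climb the time scales from the fastest. Gas enters the solution with a half-life of 0.371 s, and step 2 alone uses it with a half-life of 0.39 s, so the two are matched while starting material is plentiful. An excess of dissolved target over its solubility relaxes with a half-life of 1.05 s, shorter than the half-life of a dissolved target against over-reaction at saturated gas, 1.66 s. This half-life belongs to the excess and tells nothing of the fate of a single molecule, so we use it for one rough estimate: while crystals stand, we put dissolved target at its solubility, 1.4 mM. The side reaction, at 22 s, is slower than over-reaction, and we set it aside.

Over-reaction then runs at a steady 0.585 mM/s, the product of its constant, the saturation concentration and the solubility, and the charge does not enter it. Over the run this sums to 14.6 mM, the toll: the over-reacted product that a crystal-buffered flask pays by the end, reckoned at saturated gas. Here that is 73.1 % of the charge, so, counting the rest of the charge as target and crystals, we commit to 26.9 % for y. Beta doubles the toll to 146 % of the charge, more than was charged, so we expect no store and a target below 14.0 %. Alpha doubles the toll too, while eta and zeta leave it unchanged, so the toll shows no gain from any change and we answer none.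

The forecast gives 26 % (19 % to 33 %), names eta where we answered none, and gives 9 % after beta (4 % to 17 %), holding that “Crystals shelter the target from over-reaction with dissolved gas”.

The simulation gives 27.0 %, with eta best at 3.7 percentage points, more than the mark of 2 points, and 4.38 % after beta, so our none does not stand; zeta, with the same toll, moves the answer by −5.7 points. Over-reacted product in this flask stands at 59.4 % at 25.0 s, less than the toll's share, with dissolved gas at 73.9 % of saturation at 12.5 s. The neighbour flask charged with 0.080 M faces the same 14.6 mM, which is 18.2 % of its charge. It shows over-reacted product at 16.3 %, crystals at 45.0 %, and target and crystals together at 48.3 %.

The constants used here stand for no real mixture.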